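**Retrosynthetic overview**
1. Target 19 ⇐ desilylation of 18 ⇐ para-Claisen–Cope relay of a prenyl group from O5 through C6 (blocked by its methyl) to C8 in 16 ⇐ cross-metathesis of the 5-O-allyl flavanone 14.
2. Key disconnection: the O1–C2 bond of the pyranone ring (O1, C2, C3, C4, C4a, C8a) of 14 ⇒ open E/Z alkylidene β-keto ester 12; closure by catalytic enantioselective 6-endo oxa-Michael addition with a traceless CO2tBu group on C3, then decarboxylation.
3. Enabling feature: O1–C2 is β to the C4 ketone and C2 is a p-anisyl benzylic carbon (retro-oxa-Michael bond). C4a lies between two phenolic oxygens; capping the one next to the C6 methyl (O5) as an allyl ether leaves only the oxygen on C8a free to close, and this cap, peri to C4=O, later becomes the C8 prenyl group.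
4. 12 ⇐ Knoevenagel condensation (4-methoxybenzaldehyde) ⇐ β-keto ester 10 ⇐ ketone 8 ⇐ 2′,4′,6′-trihydroxy-3′-methylacetophenone 1 by site-selective silylation and Mitsunobu allylation.
5. Ring order: both benzene rings are bought; the pyranone ring is the only ring made and is closed last.

Key step: step 6

Remark: compound 1 is taken as a catalogue compound (otherwise one C-acetylation from 2-methylphloroglucinol).
Remark: the quinidine-derived thiourea is assumed to be the pseudoenantiomer that gives 2S; if a test run shows the opposite sense, the quinine-derived catalyst replaces it with no other change.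

**Step 1**
Reactants: 1 1-(2,4,6-trihydroxy-3-methylphenyl)ethan-1-one; 2 chlorotriisopropylsilane; 3 tert-butylchlorodimethylsilane
Product: 5 1-[6-(tert-butyldimethylsilyloxy)-2-hydroxy-3-methyl-4-(triisopropylsilyloxy)phenyl]ethan-1-one, via mono-TIPS ether 4 (not isolated)
Conditions: TIPSCl (1.05 equiv), imidazole, DMF, 0 °C; then TBSCl (1.2 equiv), rt
Reagents that add atoms: chlorotriisopropylsilane CC(C)[Si](Cl)(C(C)C)C(C)C; tert-butylchlorodimethylsilane CC(C)(C)[Si](C)(C)Cl
Why: Silyl ether formation; the 4-OH is the only phenol not chelated to the acetyl C=O and should take the bulky TIPS group first, and of the two chelated ortho-OH groups only the one next to H-5 is open to TBSCl, while the 2-OH wedged between acetyl and methyl should stay free.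

**Step 2**
Reactants: 5 1-[6-(tert-butyldimethylsilyloxy)-2-hydroxy-3-methyl-4-(triisopropylsilyloxy)phenyl]ethan-1-one; 6 prop-2-en-1-ol (allyl alcohol)
Product: 7 1-[2-(allyloxy)-6-(tert-butyldimethylsilyloxy)-3-methyl-4-(triisopropylsilyloxy)phenyl]ethan-1-one
Conditions: PPh3, DIAD, THF, 0 °C → rt
Reagents that add atoms: allyl alcohol C=CCO
Why: Mitsunobu etherification of the remaining chelated phenol with a primary allylic alcohol, a neutral method of the kind used to O-alkylate chelated 2′-OH/5-OH groups, which should leave the base-labile aryl silyl ethers untouched.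

**Step 3**
Reactants: 7 1-[2-(allyloxy)-6-(tert-butyldimethylsilyloxy)-3-methyl-4-(triisopropylsilyloxy)phenyl]ethan-1-one
Product: 8 1-[2-(allyloxy)-6-hydroxy-3-methyl-4-(triisopropylsilyloxy)phenyl]ethan-1-one
Conditions: HF·pyridine, pyridine, THF, 0 °C
Reagents that add atoms: none
Why: Fluoride desilylation; the aryl TBS ether ortho to the carbonyl should cleave well before the bulkier aryl TIPS ether, freeing only the phenol that becomes O1.

**Step 4**
Reactants: 8 1-[2-(allyloxy)-6-hydroxy-3-methyl-4-(triisopropylsilyloxy)phenyl]ethan-1-one; 9 di-tert-butyl dicarbonate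
Product: 10 tert-butyl 3-[2-(allyloxy)-6-hydroxy-3-methyl-4-(triisopropylsilyloxy)phenyl]-3-oxopropanoate
Conditions: LiHMDS (3.3 equiv), THF, −78 °C; Boc2O, −78 → −20 °C; aq. NH4Cl
Reagents that add atoms: di-tert-butyl dicarbonate CC(C)(C)OC(=O)OC(=O)OC(C)(C)C
Why: Claisen-type C-acylation of the lithium polyanion of a 2′-hydroxyacetophenone; any O-Boc phenol formed should be funnelled to the same β-keto ester by Baker–Venkataraman-type O→C transfer under the excess base.

**Step 5**
Reactants: 10 tert-butyl 3-[2-(allyloxy)-6-hydroxy-3-methyl-4-(triisopropylsilyloxy)phenyl]-3-oxopropanoate; 11 4-methoxybenzaldehyde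
Product: 12 tert-butyl 2-[2-(allyloxy)-6-hydroxy-3-methyl-4-(triisopropylsilyloxy)benzoyl]-3-(4-methoxyphenyl)prop-2-enoate (E/Z mixture)
Conditions: piperidine (10 mol %), AcOH (10 mol %), 4 Å MS, toluene, rt → 40 °C
Reagents that add atoms: 4-methoxybenzaldehyde COc1ccc(C=O)cc1
Why: Knoevenagel condensation of a β-keto ester with an aromatic aldehyde under buffered amine catalysis; the alkene geometry needs no control because the next step is stereoconvergent.

**Step 6**
Reactants: 12 tert-butyl 2-[2-(allyloxy)-6-hydroxy-3-methyl-4-(triisopropylsilyloxy)benzoyl]-3-(4-methoxyphenyl)prop-2-enoate (E/Z mixture)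
Product: 14 (2S)-5-(allyloxy)-2-(4-methoxyphenyl)-6-methyl-7-(triisopropylsilyloxy)chroman-4-one, via 3-carboxylate adduct 13 (not isolated)
Conditions: quinidine-derived 3,5-(CF3)2C6H3-thiourea (10 mol %), toluene, −25 °C; then TsOH·H2O, 80 °C
Reagents that add atoms: none
Why: The thiourea N–H bonds bind the 1,3-dicarbonyl unit of 12 while the quinuclidine nitrogen acts as general base on the only free phenol (the future O1), which adds to the benzylidene carbon in a 6-endo-trig oxa-Michael addition to give 13; TsOH at 80 °C then cleaves the tert-butyl ester and the β-keto acid decarboxylates through its enol, so no ring-opening enolate is formed. The closest known reaction is the cinchona-thiourea-catalysed enantioselective cyclisation of tert-butyl alkylidene β-keto esters of 2′-hydroxyaryl ketones to flavanones with one-pot decarboxylation. The new stereocentre C2 is set by the catalyst (face selection of the bound enone), and the step should be stereoconvergent: E- and Z-12 can interconvert under the amine catalyst by reversible conjugate addition and pass through the same bound transition state, and the C3 epimers of 13 are erased on decarboxylation. The selectivity the step needs is between the two ortho oxygens of the aroyl ring, and the substrate secures it: the oxygen next to the methyl group is capped as the allyl ether, so only the oxygen next to C8–H can close the ring (6-methyl, never 8-methyl). Enantioselectivity over racemic background closure is helped by the ester activation, which should let the ring close at −25 °C, and the allyl and TIPS ethers are stable to the acid stage.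

**Step 7**
Reactants: 14 (2S)-5-(allyloxy)-2-(4-methoxyphenyl)-6-methyl-7-(triisopropylsilyloxy)chroman-4-one; 15 2-methylbut-2-ene
Product: 16 (2S)-2-(4-methoxyphenyl)-6-methyl-5-(3-methylbut-2-enyloxy)-7-(triisopropylsilyloxy)chroman-4-one
Conditions: Grubbs II (5 mol %), 2-methylbut-2-ene/CH2Cl2, 40 °C
Reagents that add atoms: 2-methylbut-2-ene CC=C(C)C
Why: Olefin cross-metathesis of a terminal allyl ether with excess 2-methylbut-2-ene should turn O-allyl into O-prenyl with loss of propene, without touching the ketone, the silyl ether or C2.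

**Step 8**
Reactants: 16 (2S)-2-(4-methoxyphenyl)-6-methyl-5-(3-methylbut-2-enyloxy)-7-(triisopropylsilyloxy)chroman-4-one
Product: 18 (2S)-5-hydroxy-2-(4-methoxyphenyl)-6-methyl-8-(3-methylbut-2-enyl)-7-(triisopropylsilyloxy)chroman-4-one, via ortho-dienone 17 (not isolated)
Conditions: Eu(fod)3 (10 mol %), CHCl3, 60 °C
Reagents that add atoms: none
Why: Eu(III)-catalysed para-Claisen–Cope rearrangement of a 5-O-prenyl flavanone: the [3,3] shift goes to C6, which carries the methyl group and cannot rearomatise, so dienone 17 must pass the allyl unit on by Cope rearrangement to C8, the only free position, where tautomerisation gives the normal prenyl group and the free 5-OH while C2 is not involved.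

**Step 9**
Reactants: 18 (2S)-5-hydroxy-2-(4-methoxyphenyl)-6-methyl-8-(3-methylbut-2-enyl)-7-(triisopropylsilyloxy)chroman-4-one
Product: 19 (2S)-5,7-dihydroxy-2-(4-methoxyphenyl)-6-methyl-8-(3-methylbut-2-en-1-yl)chroman-4-one
Conditions: TBAF, AcOH, THF, 0 °C
Reagents that add atoms: none
Why: Fluoride desilylation buffered with acetic acid, so that no free phenoxide or enolate persists that could open the pyranone ring (retro-oxa-Michael) and erode the C2 configuration.

**Compound list**
1 | 1-(2,4,6-trihydroxy-3-methylphenyl)ethan-1-one | CC(=O)c1c(O)c(C)c(O)cc1O | starting material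
2 | chlorotriisopropylsilane | CC(C)[Si](Cl)(C(C)C)C(C)C | starting material
3 | tert-butylchlorodimethylsilane | CC(C)(C)[Si](C)(C)Cl | starting material
4 | 1-[2,6-dihydroxy-3-methyl-4-(triisopropylsilyloxy)phenyl]ethan-1-one | CC(=O)c1c(O)c(C)c(O[Si](C(C)C)(C(C)C)C(C)C)cc1O | intermediate
5 | 1-[6-(tert-butyldimethylsilyloxy)-2-hydroxy-3-methyl-4-(triisopropylsilyloxy)phenyl]ethan-1-one | CC(=O)c1c(O)c(C)c(O[Si](C(C)C)(C(C)C)C(C)C)cc1O[Si](C)(C)C(C)(C)C | intermediate
6 | prop-2-en-1-ol | C=CCO | starting material
7 | 1-[2-(allyloxy)-6-(tert-butyldimethylsilyloxy)-3-methyl-4-(triisopropylsilyloxy)phenyl]ethan-1-one | CC(=O)c1c(OCC=C)c(C)c(O[Si](C(C)C)(C(C)C)C(C)C)cc1O[Si](C)(C)C(C)(C)C | intermediate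
8 | 1-[2-(allyloxy)-6-hydroxy-3-methyl-4-(triisopropylsilyloxy)phenyl]ethan-1-one | CC(=O)c1c(OCC=C)c(C)c(O[Si](C(C)C)(C(C)C)C(C)C)cc1O | intermediate
9 | di-tert-butyl dicarbonate | CC(C)(C)OC(=O)OC(=O)OC(C)(C)C | starting material
10 | tert-butyl 3-[2-(allyloxy)-6-hydroxy-3-methyl-4-(triisopropylsilyloxy)phenyl]-3-oxopropanoate | CC(C)(C)OC(=O)CC(=O)c1c(OCC=C)c(C)c(O[Si](C(C)C)(C(C)C)C(C)C)cc1O | intermediate
11 | 4-methoxybenzaldehyde | COc1ccc(C=O)cc1 | starting material
12 | tert-butyl 2-[2-(allyloxy)-6-hydroxy-3-methyl-4-(triisopropylsilyloxy)benzoyl]-3-(4-methoxyphenyl)prop-2-enoate, E/Z mixture | COc1ccc(C=C(C(=O)OC(C)(C)C)C(=O)c2c(OCC=C)c(C)c(O[Si](C(C)C)(C(C)C)C(C)C)cc2O)cc1 | intermediate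
13 | tert-butyl (2S)-5-(allyloxy)-2-(4-methoxyphenyl)-6-methyl-4-oxo-7-(triisopropylsilyloxy)chromane-3-carboxylate, C3 epimers | COc1ccc([C@@H]2C(C(=O)OC(C)(C)C)C(=O)c3c(OCC=C)c(C)c(O[Si](C(C)C)(C(C)C)C(C)C)cc3O2)cc1 | intermediate
14 | (2S)-5-(allyloxy)-2-(4-methoxyphenyl)-6-methyl-7-(triisopropylsilyloxy)chroman-4-one | COc1ccc([C@@H]2CC(=O)c3c(OCC=C)c(C)c(O[Si](C(C)C)(C(C)C)C(C)C)cc3O2)cc1 | intermediate
15 | 2-methylbut-2-ene | CC=C(C)C | starting material
16 | (2S)-2-(4-methoxyphenyl)-6-methyl-5-(3-methylbut-2-enyloxy)-7-(triisopropylsilyloxy)chroman-4-one | COc1ccc([C@@H]2CC(=O)c3c(OCC=C(C)C)c(C)c(O[Si](C(C)C)(C(C)C)C(C)C)cc3O2)cc1 | intermediate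
17 | (2S)-2-(4-methoxyphenyl)-6-methyl-6-(2-methylbut-3-en-2-yl)-7-(triisopropylsilyloxy)-2,3-dihydro-4H-chromene-4,5(6H)-dione, C6 epimers | COc1ccc([C@@H]2CC(=O)C3=C(O2)C=C(O[Si](C(C)C)(C(C)C)C(C)C)C(C)(C(C)(C)C=C)C3=O)cc1 | intermediate
18 | (2S)-5-hydroxy-2-(4-methoxyphenyl)-6-methyl-8-(3-methylbut-2-enyl)-7-(triisopropylsilyloxy)chroman-4-one | COc1ccc([C@@H]2CC(=O)c3c(O)c(C)c(O[Si](C(C)C)(C(C)C)C(C)C)c(CC=C(C)C)c3O2)cc1 | intermediate
19 | (2S)-5,7-dihydroxy-2-(4-methoxyphenyl)-6-methyl-8-(3-methylbut-2-en-1-yl)chroman-4-one | COc1ccc([C@@H]2CC(=O)c3c(O)c(C)c(O)c(CC=C(C)C)c3O2)cc1 | target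

Total step count: 9. Longest linear sequence: 9 steps (from 1).

**Steps most likely to fail, with fallbacks**

Step 6. Enantiocontrol may be lost in the ring closure. The aroyl group is flanked by two ortho oxygens and twisted out of conjugation, which may slow the catalysed pathway relative to uncatalysed (racemic) closure. The p-anisyl benzylic C–O bond also favours ring opening and reclosure during the hot acid decarboxylation. The fallback sets out from 8 and returns at 14. Compound 8 is condensed with N,N-dimethylformamide dimethyl acetal (toluene, 90 °C) to the enaminone (E)-1-[2-(allyloxy)-6-hydroxy-3-methyl-4-(triisopropylsilyloxy)phenyl]-3-(dimethylamino)prop-2-en-1-one F1. Acid (conc. HCl, CH2Cl2, rt) closes this to the chromone 5-(allyloxy)-6-methyl-7-(triisopropylsilyloxy)-4H-chromen-4-one F2. Rhodium-catalysed enantioselective 1,4-addition of 4-methoxyphenylboronic acid to F2 (Rh(I) with a chiral electron-poor bisphosphine or chiral diene, toluene/water, no added base), a known route from chromones to flavanones, should then give 14, with the ligand antipode chosen for 2S.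

Step 8. The rearrangement may stall or divert. The first [3,3] shift has to create two adjacent quaternary carbons (C6 and the CMe2 terminus) beside the bulky silyl ether, so ionisation of the prenyl ether (loss of prenyl or a [1,3] shift) or arrest at the ortho-dienone may compete. The fallback sets out from 14 and returns at 19. The allyl ether of 14 is removed with Pd(PPh3)4/morpholine (THF, rt) to give (2S)-5-hydroxy-2-(4-methoxyphenyl)-6-methyl-7-(triisopropylsilyloxy)chroman-4-one F3. The silyl ether is removed with TBAF/AcOH to give (2S)-5,7-dihydroxy-2-(4-methoxyphenyl)-6-methylchroman-4-one F4. F4 is then C-prenylated at C8, its only free nucleophilic ring carbon, by Friedel–Crafts alkylation with 2-methylbut-3-en-2-ol and BF3·OEt2 (dioxane, rt) to give 19; the acidic, base-free conditions should leave C2 intact.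

Step 2. Etherification may fail or scramble the protecting groups. The 2-OH is chelated to the acetyl group and flanked by the methyl group, so the Mitsunobu reaction may stop before O-alkylation, and silyl migration between phenolic oxygens would destroy the site differentiation of step 1. The fallback sets out from 1 and returns at 8. Compound 1 is protected with MOMCl/i-Pr2NEt (CH2Cl2, 0 °C), which should again spare the hindered chelated 2-OH, to give 1-[2-hydroxy-4,6-bis(methoxymethoxy)-3-methylphenyl]ethan-1-one F5. The base-stable acetals then allow a forcing Williamson allylation (allyl bromide, K2CO3, DMF, 60 °C) to 1-[2-(allyloxy)-4,6-bis(methoxymethoxy)-3-methylphenyl]ethan-1-one F6. Both acetals are removed (HCl, MeOH, 40 °C; the allyl ether is acid-stable) to give 1-[2-(allyloxy)-4,6-dihydroxy-3-methylphenyl]ethan-1-one F7. TIPSCl/imidazole (DMF, 0 °C) should then silylate only the non-chelated 4-OH to give 8.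

**Further compounds**
F1 | step 6 | (E)-1-[2-(allyloxy)-6-hydroxy-3-methyl-4-(triisopropylsilyloxy)phenyl]-3-(dimethylamino)prop-2-en-1-one | CN(C)/C=C/C(=O)c1c(OCC=C)c(C)c(O[Si](C(C)C)(C(C)C)C(C)C)cc1O
F2 | step 6 | 5-(allyloxy)-6-methyl-7-(triisopropylsilyloxy)-4H-chromen-4-one | O=c1ccoc2cc(O[Si](C(C)C)(C(C)C)C(C)C)c(C)c(OCC=C)c12
F3 | step 8 | (2S)-5-hydroxy-2-(4-methoxyphenyl)-6-methyl-7-(triisopropylsilyloxy)chroman-4-one | COc1ccc([C@@H]2CC(=O)c3c(O)c(C)c(O[Si](C(C)C)(C(C)C)C(C)C)cc3O2)cc1
F4 | step 8 | (2S)-5,7-dihydroxy-2-(4-methoxyphenyl)-6-methylchroman-4-one | COc1ccc([C@@H]2CC(=O)c3c(O)c(C)c(O)cc3O2)cc1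
F5 | step 2 | 1-[2-hydroxy-4,6-bis(methoxymethoxy)-3-methylphenyl]ethan-1-one | CC(=O)c1c(O)c(C)c(OCOC)cc1OCOC
F6 | step 2 | 1-[2-(allyloxy)-4,6-bis(methoxymethoxy)-3-methylphenyl]ethan-1-one | CC(=O)c1c(OCC=C)c(C)c(OCOC)cc1OCOC
F7 | step 2 | 1-[2-(allyloxy)-4,6-dihydroxy-3-methylphenyl]ethan-1-one | CC(=O)c1c(OCC=C)c(C)c(O)cc1O
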